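The earlier runs and the new flask were generated by integration from invented constants; noise was put on by code.

At 5.00 h Thursday's flask holds 24% left-handed substrate against 37% right-handed substrate, each charged as half of the total.

| flask | left-handed substrate | right-handed substrate | reagent | free catalyst | added ligand | remark | time |
|---|---|---|---|---|---|---|---|
| Thursday's | 0.53 M | 0.53 M | 1.2 M (fed, over 12 min) | 80 mM | 170 mM | run made earlier; the fed solution adds 0.25 times the starting volume |  |
| Tuesday's | 0.27 M | 0.27 M | 0.795 M (fed, over 12 min) | 80 mM | 170 mM | run made earlier; the fed solution adds 0.25 times the starting volume |  |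
| winter | 0.53 M | 0.53 M | 0.795 M (fed, over 12 min) | 80 mM | 170 mM | the fed solution adds 0.25 times the starting volume | 15 h |
| spring | 0.53 M | 0.53 M | 0.795 M (fed, over 12 min) | 20 mM | 170 mM | the fed solution adds 0.25 times the starting volume | 15 h |

| run | time / h | right-handed substrate / % | left-handed substrate / % | left-handed product / % |
|---|---|---|---|---|
| Thursday's | 0.417 | 48 | 45 | 8 |
| Thursday's | 0.667 | 43 | 38 | 10 |
| Thursday's | 1.00 | 41 | 39 | 12 |
| Thursday's | 2.00 | 42 | 33 | 18 |
| Thursday's | 3.00 | 38 | 28 | 20 |
| Thursday's | 5.00 | 37 | 24 | 26 |
| Tuesday's | 0.833 | 46 | 41 | 8 |
| Tuesday's | 2.00 | 42 | 35 | 14 |
| Tuesday's | 2.50 | 42 | 33 | 15 |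
| Tuesday's | 4.00 | 41 | 29 | 19 |
| Tuesday's | 5.00 | 42 | 34 | 20 |

(readings scatter by 1.5 percentage points)

- free catalyst is single-handed; left-handed substrate and right-handed substrate are mirror images of each other, charged as a racemate, each of them at the stated concentration
- charges are per starting volume, the dose included; the dosed solution carries all of it
- steps under discussion: 2 free catalyst <-> resting dimer; free catalyst -> spent catalyst; reagent + free catalyst + left-handed substrate -> free catalyst + left-handed product; free catalyst + added ligand <-> idle complex; reagent + free catalyst + right-handed substrate -> free catalyst + right-handed product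
- an excess is the difference of the two amounts in percent of their sum
- an excess is below zero if the other one leads
- no earlier run changes the charge of free catalyst; that part of a forecast is a guess

- which one finishes higher in excess of right-handed substrate over left-handed substrate among what is left of the two ("neither" within 2 percentage points) (winter / spring / neither)
- excess of right-handed substrate over left-handed substrate among what is left of the two at the end, winter
- excess of right-handed substrate over left-handed substrate among what is left of the two at the end, spring

How sharply does the free catalyst tell the two apart? I call ln(charged/left) the reach of a substrate. If each step is first order in its substrate, both substrates share one reagent and one catalyst, so the ratio of their reaches stays constant however those two run down. Thursday's readings give 2.44 for the left-handed reach over the right-handed reach, the selectivity factor s. It is a reading: Tuesday's flask gives 2.74 at 4.00 h.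

So an excess needs one further number, the left-handed reach. How far does winter get? Thursday's left-handed product creeps from 20% to 26% in the last two hours, and from the left-handed rate divided by the reagent concentration in both runs the forecast concludes that “the catalyst is dying, roughly hyperbolically”, with a winter reach of about 0.7. With s, I turn that reach into an excess of 20.4%, lower than the forecast's 21%.

And spring? Its c(free catalyst) of 20 mM is a quarter of winter's, and the order is a guess. A strict quarter of the reach gives me 5.16%, lower than the forecast's figure, which rests on a reach of 0.25.

The forecast says winter leads, with 21% (16% to 28%) for winter and 8% (5% to 14%) for spring.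

The flask gives 19.8% for winter and 6.64% for spring, so winter leads.

    2 free catalyst ⇌ resting dimer (K = 91.0 L mol⁻¹, k = 0.00620 L mol⁻¹ s⁻¹)
    free catalyst → spent catalyst (k = 2.40 × 10⁻⁴ s⁻¹)
    reagent + free catalyst + left-handed substrate → free catalyst + left-handed product (k = 0.00670 L² mol⁻² s⁻¹)
    free catalyst + added ligand ⇌ idle complex (K = 15.0 L mol⁻¹, k = 0.00400 L mol⁻¹ s⁻¹)
    reagent + free catalyst + right-handed substrate → free catalyst + right-handed product (k = 0.00280 L² mol⁻² s⁻¹)

The main reason for the gap is spring's smaller charge of free catalyst: with winter's charge, spring's excess is 19.8% instead of 6.64%. At 15.0 h winter keeps 50% of its left-handed substrate, and s turns that into 20.0%. The neighbour flask with 0.32 M of free catalyst keeps 23%, for which s gives 40.5%, and that flask stands at 40.1%.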